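**Retrosynthetic overview**
1. The strategy rests on the butenolide ring O–C21–C22(CH3)=C23–C24(=O). Its only ring alkene, C22=C23, is disconnected by ring-closing metathesis to the C21 acrylate of an isopropenyl carbinol; this ring is formed last.
2. C12–C13 is disconnected to a primary C12 alkyllithium of the decalin half and the dimethylamide carbon (C13) of an L-tartrate dioxolane that already carries C14, C15 and the C21 isopropenyl carbinol. The C13 methylidene is added by Wittig methylenation.
3. C14 and C15 come from L-tartaric acid. C21 is set on the small fragment by oxazaborolidine reduction of the isopropenyl ketone, in the Felkin–Anh sense.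
4. The decalin half comes from (+)-larixol, which supplies rings A and B with C5, C6 (6α-OH), C9 and C10. The side chain is cut back to C12, the 8(17)-alkene becomes the 8α-carbinol, and the 4α-methyl (C18) is oxidised through the 6α-nitrite by a 1,5-hydrogen shift.
5. Ring order: rings A and B from the pool, then a temporary C8–O–C12 γ-lactone and a 6,18-oxolane acetal, then the tartrate dioxolane, then the butenolide.

Key step: step 18

Remark: a 6α-hydroxyl and an 18-aldehyde on this trans-decalin lie about 2.5 Å apart and are ring–chain tautomers of a 6,18-lactol, so the pair is carried as the cyclic methyl acetal (both C18 epimers) and the target is taken as the open form drawn.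

Numbering: decalin C1–C10 (ring A C1–C5/C10, ring B C5–C10), C18 = 4α carbon, C11–C12 chain, C13 (=CH2), C14/C15 diol, lactone C21 (γ), C22 (β, methyl), C23 (α), C24 (C=O).

**Route**

Step 1
Reactants: 1 (+)-larixol
Product: 2 6α-hydroxy-14,15-dinorlabd-8(17)-en-13-one
Conditions: KMnO4, MgSO4, acetone/H2O, 0 °C
Reagents that add atoms: none
Why: Permanganate degradation of the tertiary vinyl carbinol (dihydroxylation, glycol cleavage and loss of C14 and C15) is the standard way to cut a labdane 13-ol side chain to the 13-methyl ketone, and the hindered exocyclic alkene and 6α-hydroxyl should survive at 0 °C.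

Step 2
Reactants: 2 6α-hydroxy-14,15-dinorlabd-8(17)-en-13-one
Product: 3 12-acetoxy-8α,17-epoxy-13,14,15,16-tetranorlabdan-6α-ol
Conditions: m-CPBA (4 equiv), NaHCO3, CH2Cl2, 0 °C → 40 °C
Reagents that add atoms: 3-chloroperbenzoic acid, OOC(=O)c1cccc(Cl)c1
Why: Prilezhaev epoxidation should occur from the α face because the axial C10 methyl shields the β face (this sets C8), and the slower Baeyer–Villiger oxidation of the methyl ketone migrates the primary C12 in preference to methyl to give the C12 acetate.

Step 3
Reactants: 3 12-acetoxy-8α,17-epoxy-13,14,15,16-tetranorlabdan-6α-ol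
Product: 4 13,14,15,16-tetranorlabdane-6α,8α,12-triol
Conditions: LiAlH4, THF, 0 °C → reflux
Reagents that add atoms: none
Why: Hydride opens the spiro-epoxide by SN2 attack at the unsubstituted C17, leaving the equatorial 8α-hydroxyl and axial 8β-methyl, and cleaves the acetate in the same operation.

Step 4
Reactants: 4 13,14,15,16-tetranorlabdane-6α,8α,12-triol
Product: 5 6α-hydroxysclareolide (6α-hydroxy-13,14,15,16-tetranorlabdan-12,8α-olide)
Conditions: TEMPO (2,2,6,6-tetramethylpiperidin-1-oxyl, 10 mol %), PhI(OAc)2 (2.2 equiv), CH2Cl2, rt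
Reagents that add atoms: none
Why: Oxoammonium oxidation is selective for the primary alcohol, the aldehyde closes on the tertiary 8-hydroxyl to a lactol that is oxidised on to the γ-lactone (oxidative lactonisation of a 1,4-diol), and the hindered secondary 6α-hydroxyl should be left as the only free hydroxyl.

Step 5
Reactants: 5 6α-hydroxysclareolide
Product: 8 (E)-18-oxime (6α-hydroxy-18-hydroxyimino-13,14,15,16-tetranorlabdan-12,8α-olide; 4α-CH=NOH, 4β-CH3), via 6α-nitrite ester 6 (not isolated), via 18-nitroso compound 7 (not isolated)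
Conditions: NOCl, pyridine, −20 °C; hν (Hg lamp, Pyrex), toluene, 10 °C; then i-PrOH, 80 °C
Reagents that add atoms: nitrosyl chloride, O=NCl
Why: Barton nitrite photolysis: O–N homolysis gives the 6α-alkoxy radical, which abstracts hydrogen through a six-membered transition state from the 4α-methyl held syn-pentane to it (the 4β and 10β methyls are remote), NO recombines at C18 and the nitroso compound tautomerises to the oxime, so C4 becomes stereogenic with the oxidised carbon α.

Step 6
Reactants: 8 (E)-18-oxime
Product: 10 6α,18-epoxy-18-methoxy-13,14,15,16-tetranorlabdan-12,8α-olide (cyclic methyl acetal; both C18 epimers), via 6α,18-lactol 9 (not isolated)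
Conditions: NaNO2, AcOH/H2O, 10 °C; then pyridinium p-toluenesulfonate, MeOH, rt
Reagents that add atoms: methanol, CO
Why: Nitrosative deoximation frees the aldehyde, which closes at once on the 6α-hydroxyl to the five-membered lactol, and acid-catalysed acetal exchange with methanol (Fischer-type) fixes it as the methyl acetal while the γ-lactone is inert.

Step 7
Reactants: 10 cyclic methyl acetal lactone
Product: 11 6α,18-epoxy-18-methoxy-13,14,15,16-tetranorlabdane-8α,12-diol
Conditions: LiAlH4, THF, 0 °C → rt
Reagents that add atoms: none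
Why: Hydride reduction of the γ-lactone gives the 1,4-diol (tertiary 8α-hydroxyl, primary 12-hydroxyl), and the acetal is stable to hydride.

Step 8
Reactants: 11 acetal diol
Product: 13 8α-(triethylsilyloxy)-6α,18-epoxy-18-methoxy-13,14,15,16-tetranorlabdan-12-ol, via 8,12-bis(triethylsilyl) ether 12 (not isolated)
Conditions: Et3SiOTf (2.5 equiv), 2,6-lutidine, CH2Cl2, −78 → 0 °C; then MeOH, pyridinium p-toluenesulfonate, 0 °C
Reagents that add atoms: triethylsilyl trifluoromethanesulfonate, CC[Si](CC)(CC)OS(=O)(=O)C(F)(F)F
Why: The silyl triflate silylates both hydroxyls, and mild acid methanolysis then removes only the unhindered primary silyl ether, leaving the tertiary C8 ether that must block tetrahydrofuran formation once C12 carries a leaving group.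

Step 9
Reactants: 13 8-silyl ether 12-alcohol
Product: 14 12-iodo-8α-(triethylsilyloxy)-6α,18-epoxy-18-methoxy-13,14,15,16-tetranorlabdane
Conditions: I2, PPh3, imidazole, CH2Cl2, 0 °C
Reagents that add atoms: iodine, II
Why: Garegg–Samuelsson (Appel-type) iodination converts the primary alcohol through its alkoxyphosphonium salt by SN2, and the imidazole buffer protects the acetal and silyl ether.

Step 10
Reactants: 15 dimethyl 2,3-O-isopropylidene-L-tartrate
Product: 16 (4R,5R)-N,N,N′,N′,2,2-hexamethyl-1,3-dioxolane-4,5-dicarboxamide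
Conditions: Me2NH (40% aq.), MeOH, rt
Reagents that add atoms: dimethylamine, CNC
Why: Aminolysis of the α-alkoxy-activated esters gives the bis(dimethylamide) without touching the two stereocentres.

Step 11
Reactants: 16 bis(dimethylamide); 17 isopropenylmagnesium bromide
Product: 18 (4R,5R)-5-(2-methylprop-2-enoyl)-N,N,2,2-tetramethyl-1,3-dioxolane-4-carboxamide
Conditions: THF, −15 °C; inverse quench into cold 1 M HCl
Reagents that add atoms: none
Why: Grignard addition to the C2-symmetric diamide stops at mono-addition because the chelated magnesium hemiaminal neither collapses nor lets the second amide react, and the acidic quench protonates the released amine before it can add to the enone.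

Step 12
Reactants: 18 isopropenyl ketone amide
Product: 19 (4R,5S)-5-[(1R)-1-hydroxy-2-methylprop-2-enyl]-N,N,2,2-tetramethyl-1,3-dioxolane-4-carboxamide (hydroxyl syn to the adjacent ring oxygen)
Conditions: (R)-2-methyl-CBS-oxazaborolidine [(R)-1-methyl-3,3-diphenyltetrahydro-1H,3H-pyrrolo[1,2-c][1,3,2]oxazaborole] (0.5 equiv), catecholborane, toluene, −78 °C
Reagents that add atoms: none
Why: Corey–Bakshi–Shibata reduction delivers hydride 1,2 with the α-methylvinyl group as the larger substituent, giving the (R)-carbinol at C21, the same face that Felkin–Anh attack anti to the dioxolane C–O bond selects, so reagent and substrate control should reinforce each other without conjugate reduction.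

Step 13
Reactants: 19 allylic alcohol amide
Product: 20 triethylsilyl ether of 19
Conditions: Et3SiCl, imidazole, DMF, 0 °C → rt
Reagents that add atoms: chlorotriethylsilane, CC[Si](Cl)(CC)CC
Why: Standard silylation masks the only acidic proton of the fragment before it meets the alkyllithium.

Step 14
Reactants: 14 C12 iodide; 20 silyl ether amide
Product: 22 C13 ketone (C12–C13 bond formed; decalin half joined to the dioxolane), via C12 alkyllithium 21 (not isolated)
Conditions: t-BuLi (2.1 equiv), Et2O/pentane, −78 °C; then 20, THF, −78 → −40 °C; aq. NH4Cl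
Reagents that add atoms: none
Why: Iodine–lithium exchange gives the primary alkyllithium, which adds once to the dimethylamide because the lithium hemiaminal persists until the quench (acyl substitution), and silyl ethers, acetal and acetonide are inert at −78 °C.

Step 15
Reactants: 22 C13 ketone
Product: 23 C13 methylidene compound (8-O and 21-O triethylsilyl ethers)
Conditions: Ph3PCH3Br, KN(SiMe3)2, THF, 0 °C; then 22, −78 °C → rt
Reagents that add atoms: methyltriphenylphosphonium bromide, C[P+](c1ccccc1)(c1ccccc1)c1ccccc1.[Br-]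
Why: Wittig methylenation of the unhindered ketone with the non-stabilised ylide is faster than enolisation toward C14, whose trans-dioxolane configuration is in any case the thermodynamic one.

Step 16
Reactants: 23 bis(silyl ether)
Product: 24 diol (free tertiary C8 and secondary C21 hydroxyls)
Conditions: Bu4NF (4 equiv), THF, rt → 45 °C
Reagents that add atoms: none
Why: Fluoride cleaves both triethylsilyl ethers, and nothing else in the molecule (alkenes, acetonide, methyl acetal) responds to it.

Step 17
Reactants: 24 diol; 25 acryloyl chloride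
Product: 26 C21 acrylate of the isopropenyl carbinol (metathesis precursor)
Conditions: i-Pr2NEt, CH2Cl2, −20 → 0 °C
Reagents that add atoms: none
Why: O-acylation takes place only at the secondary allylic C21 hydroxyl because the tertiary, neopentyl-like C8 hydroxyl is not acylated by an acid chloride and amine base at 0 °C.

Step 18
Reactants: 26 C21 acrylate
Product: 27 protected butenolide (4-methyl-2(5H)-furanone ring closed; acetonide and methyl acetal retained)
Conditions: second-generation Hoveyda–Grubbs catalyst RuCl2(H2IMes)(=CH-C6H4-2-O-i-Pr) (10 mol %), 1,4-benzoquinone (20 mol %), toluene (2 mM), 80 °C, Ar sparge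
Reagents that add atoms: none
Why: Olefin metathesis by the Chauvin mechanism: the ruthenium alkylidene loads on the terminal acrylate CH=CH2, the only monosubstituted alkene, the resulting C23 carbene adds intramolecularly to the isopropenyl C22=CH2 to give a ruthenacyclobutane, and cycloreversion releases the methylidene (in the end ethylene) and leaves the C22=C23 bond. The closest known reaction type is the ring-closing metathesis of acrylates of 2-methylallylic alcohols to 4-methylbutenolides with N-heterocyclic-carbene ruthenium catalysts. The ring closed is the five-membered lactone O–C21–C22=C23–C24, made by joining the two alkenes that hang from the same carbinol carbon, so the new alkene is necessarily endocyclic and cis. No stereocentre is formed, and C21, already fixed, is not epimerised because the lactone with its acidic γ-hydrogen appears only under these neutral conditions. The step needs chemoselectivity among three alkenes: the C13 methylidene is 1,1-disubstituted and hindered, and any ring through it (a seven-membered lactone from C23 or a cyclopentene from C22) would be trans-fused to the dioxolane across C14–C15, so only the butenolide closure is geometrically easy. Removal of ethylene and the benzoquinone hydride scavenger should suppress the reverse reaction and alkene migration.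

Step 19
Reactants: 27 protected butenolide
Product: 28 target CNP0156243.1
Conditions: 2 M aq. HCl/THF (1:3), 0 °C → rt
Reagents that add atoms: water, O
Why: Aqueous acid hydrolyses the trans-acetonide to the C14/C15 diol and the cyclic methyl acetal to the lactol, which opens to the 6α-hydroxy-18-aldehyde, while the butenolide and the tertiary alcohol should tolerate the mild conditions.

**Compound list**
1 | (+)-larixol, (13S)-labda-8(17),14-diene-6α,13-diol | C=C[C@@](C)(O)CC[C@@H]1[C@@]2(C)CCCC(C)(C)[C@@H]2[C@@H](O)CC1=C | starting material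
2 | 6α-hydroxy-14,15-dinorlabd-8(17)-en-13-one | CC(=O)CC[C@@H]1[C@@]2(C)CCCC(C)(C)[C@@H]2[C@@H](O)CC1=C | intermediate
3 | 12-acetoxy-8α,17-epoxy-13,14,15,16-tetranorlabdan-6α-ol | CC(=O)OCC[C@@H]1[C@@]2(C)CCCC(C)(C)[C@@H]2[C@@H](O)C[C@@]1(C3)O3 | intermediate
4 | 13,14,15,16-tetranorlabdane-6α,8α,12-triol | OCC[C@@H]1[C@@]2(C)CCCC(C)(C)[C@@H]2[C@@H](O)C[C@@]1(C)O | intermediate
5 | 6α-hydroxysclareolide | O=C1C[C@@H]2[C@@]3(C)CCCC(C)(C)[C@@H]3[C@@H](O)C[C@@]2(C)O1 | intermediate
6 | 6α-nitrite ester of 5 | O=C1C[C@@H]2[C@@]3(C)CCCC(C)(C)[C@@H]3[C@@H](ON=O)C[C@@]2(C)O1 | intermediate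
7 | 18-nitroso-6α-hydroxy lactone | O=C1C[C@@H]2[C@@]3(C)CCC[C@@](C)(CN=O)[C@@H]3[C@@H](O)C[C@@]2(C)O1 | intermediate
8 | (E)-18-oxime of the 6α-hydroxy lactone | O=C1C[C@@H]2[C@@]3(C)CCC[C@@](C)(/C=N/O)[C@@H]3[C@@H](O)C[C@@]2(C)O1 | intermediate
9 | 6α,18-lactol lactone | O=C1C[C@@H]2[C@@]3(C)CCC[C@@]4(C)C(O)O[C@H]([C@H]34)C[C@@]2(C)O1 | intermediate
10 | 6α,18-epoxy-18-methoxy-13,14,15,16-tetranorlabdan-12,8α-olide | O=C1C[C@@H]2[C@@]3(C)CCC[C@@]4(C)C(OC)O[C@H]([C@H]34)C[C@@]2(C)O1 | intermediate
11 | 6α,18-epoxy-18-methoxy-13,14,15,16-tetranorlabdane-8α,12-diol | OCC[C@@H]1[C@@]2(C)CCC[C@@]3(C)C(OC)O[C@H]([C@H]23)C[C@@]1(C)O | intermediate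
12 | 8,12-bis(triethylsilyl) ether of 11 | CC[Si](CC)(CC)OCC[C@@H]1[C@@]2(C)CCC[C@@]3(C)C(OC)O[C@H]([C@H]23)C[C@@]1(C)O[Si](CC)(CC)CC | intermediate
13 | 8α-triethylsilyloxy 12-alcohol | OCC[C@@H]1[C@@]2(C)CCC[C@@]3(C)C(OC)O[C@H]([C@H]23)C[C@@]1(C)O[Si](CC)(CC)CC | intermediate
14 | 8α-triethylsilyloxy 12-iodide | ICC[C@@H]1[C@@]2(C)CCC[C@@]3(C)C(OC)O[C@H]([C@H]23)C[C@@]1(C)O[Si](CC)(CC)CC | intermediate
15 | dimethyl 2,3-O-isopropylidene-L-tartrate | COC(=O)[C@@H]1OC(C)(C)O[C@H]1C(=O)OC | starting material
16 | (4R,5R)-N,N,N′,N′,2,2-hexamethyl-1,3-dioxolane-4,5-dicarboxamide | CN(C)C(=O)[C@@H]1OC(C)(C)O[C@H]1C(=O)N(C)C | intermediate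
17 | isopropenylmagnesium bromide | C=C(C)[Mg]Br | starting material
18 | (4R,5R)-5-(2-methylprop-2-enoyl)-N,N,2,2-tetramethyl-1,3-dioxolane-4-carboxamide | CN(C)C(=O)[C@@H]1OC(C)(C)O[C@H]1C(=O)C(C)=C | intermediate
19 | (4R,5S)-5-[(1R)-1-hydroxy-2-methylprop-2-enyl]-N,N,2,2-tetramethyl-1,3-dioxolane-4-carboxamide | CN(C)C(=O)[C@@H]1OC(C)(C)O[C@H]1[C@H](O)C(C)=C | intermediate
20 | triethylsilyl ether of 19 | CN(C)C(=O)[C@@H]1OC(C)(C)O[C@H]1[C@H](O[Si](CC)(CC)CC)C(C)=C | intermediate
21 | C12 alkyllithium from 14 | [Li]CC[C@@H]1[C@@]2(C)CCC[C@@]3(C)C(OC)O[C@H]([C@H]23)C[C@@]1(C)O[Si](CC)(CC)CC | intermediate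
22 | C13 ketone | O=C(CC[C@@H]1[C@@]2(C)CCC[C@@]3(C)C(OC)O[C@H]([C@H]23)C[C@@]1(C)O[Si](CC)(CC)CC)[C@@H]1OC(C)(C)O[C@H]1[C@H](O[Si](CC)(CC)CC)C(C)=C | intermediate
23 | C13 methylidene bis(triethylsilyl) ether | C=C(CC[C@@H]1[C@@]2(C)CCC[C@@]3(C)C(OC)O[C@H]([C@H]23)C[C@@]1(C)O[Si](CC)(CC)CC)[C@@H]1OC(C)(C)O[C@H]1[C@H](O[Si](CC)(CC)CC)C(C)=C | intermediate
24 | C8,C21-diol | C=C(CC[C@@H]1[C@@]2(C)CCC[C@@]3(C)C(OC)O[C@H]([C@H]23)C[C@@]1(C)O)[C@@H]1OC(C)(C)O[C@H]1[C@H](O)C(C)=C | intermediate
25 | acryloyl chloride | C=CC(=O)Cl | starting material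
26 | C21 acrylate (metathesis precursor) | C=C(CC[C@@H]1[C@@]2(C)CCC[C@@]3(C)C(OC)O[C@H]([C@H]23)C[C@@]1(C)O)[C@@H]1OC(C)(C)O[C@H]1[C@H](OC(=O)C=C)C(C)=C | intermediate
27 | protected butenolide | C=C(CC[C@@H]1[C@@]2(C)CCC[C@@]3(C)C(OC)O[C@H]([C@H]23)C[C@@]1(C)O)[C@@H]1OC(C)(C)O[C@H]1[C@@H]1OC(=O)C=C1C | intermediate
28 | CNP0156243.1 | C=C(CC[C@@H]1[C@@]2(C)CCC[C@@](C)(C=O)[C@@H]2[C@@H](O)C[C@@]1(C)O)[C@H](O)[C@@H](O)[C@@H]1OC(=O)C=C1C | target

**Totals**
Total step count: 19. Longest linear sequence: 15 steps (steps 1–9, then 14–19); steps 10–13 build the tartrate fragment.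

**Steps most likely to fail**

Step 5 (nitrite photolysis). The 6α-alkoxy radical may fragment across C5–C6 or recombine with NO before abstracting hydrogen, and the nitroso dimer may not tautomerise cleanly. The fallback sets out from 5 and uses the hypoiodite reaction (Pb(OAc)4, I2, CaCO3, hν, cyclohexane, reflux). Two successive 1,5-hydrogen transfers from the 6α-hypoiodite should carry C18 to the aldehyde level and close the 18-iodo-6α,18-epoxy lactone F1. Solvolysis of this α-iodo ether in MeOH with NaHCO3 returns to the route at 10.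

Step 18 (ring-closing metathesis). Loading of ruthenium on the electron-poor acrylate and closure onto the 1,1-disubstituted alkene may be slow enough for catalyst decay, alkene migration and intermolecular metathesis to compete. The fallback sets out from 24, which is esterified with (2E)-octa-2,7-dienoic acid (2,4,6-trichlorobenzoyl chloride, Et3N, 4-dimethylaminopyridine, toluene) to the relay ester F4. The same ruthenium catalyst should load on the unhindered terminal alkene of the tether, expel cyclopentene and so arrive as the C23 carbene next to the isopropenyl group. Closure returns to the route at 27.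

Step 12 (ketone reduction). Facial selectivity may be poor if reagent control and the substrate bias do not reinforce each other as assumed, and the borane may hydroborate the alkene. The fallback sets out from 18, which is reduced under chelation control (Zn(BH4)2, Et2O, −30 °C) to the C21-epimeric anti alcohol F2. Mitsunobu inversion (4-nitrobenzoic acid, PPh3, diisopropyl azodicarboxylate, THF) gives the inverted 4-nitrobenzoate F3, and methanolysis (K2CO3, MeOH) returns to the route at 19.

**Further compounds**
F1 | step 5 | 18-iodo-6α,18-epoxy-13,14,15,16-tetranorlabdan-12,8α-olide | O=C1C[C@@H]2[C@@]3(C)CCC[C@@]4(C)C(I)O[C@H]([C@H]34)C[C@@]2(C)O1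
F2 | step 12 | C21-epimeric (anti) allylic alcohol amide | CN(C)C(=O)[C@@H]1OC(C)(C)O[C@H]1[C@@H](O)C(C)=C
F3 | step 12 | inverted 4-nitrobenzoate of the allylic alcohol amide | CN(C)C(=O)[C@@H]1OC(C)(C)O[C@H]1[C@H](OC(=O)c2ccc(cc2)[N+](=O)[O-])C(C)=C
F4 | step 18 | C21 (2E)-octa-2,7-dienoate relay ester | C=C(CC[C@@H]1[C@@]2(C)CCC[C@@]3(C)C(OC)O[C@H]([C@H]23)C[C@@]1(C)O)[C@@H]1OC(C)(C)O[C@H]1[C@H](OC(=O)/C=C/CCCC=C)C(C)=C
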